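**Plan**

1. Labdane numbering is used: ring A = C1–C5 + C10, ring B = C5–C10; C2 carries OMe, C4 the gem-dimethyl pair, C8 the exocyclic methylene C17, C9 the chain C11–C16.
2. Cuts: C12–C13 (Negishi coupling with an enol triflate that carries C16–OAc and the C15 ester); C9–C11 (carbonylation of a C9 enol triflate); C3–C4 together with C2–OMe (ring A); C10–C1 and C10–C20 (two alkylations of (S)-carvone).
3. Forward: (S)-carvone is ring B; methylation and allylation build C10; the key step then closes ring A: protonation of the isopropenyl group on C5 gives the C4 cation, C3 of the allyl group on C10 attacks it, and methanol enters at C2. Afterwards the carvone ketone (C9) is converted into the C9 chain and the carvone methyl (C17) into the exocyclic methylene.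
4. Enabling feature: a 1,6-diene made of a 1,1-disubstituted alkene on C5 and a monosubstituted alkene on C10, held trans-diequatorial on neighbouring ring B atoms. Cation stability dictates 6-endo closure, and the syn-axial methyl groups on C4 and C10 leave only the equatorial face of C2 open.
5. Stereochemistry: C5 from (S)-carvone; C10 by alkylation anti to isopropenyl; C2 in the key step; C9 by dienolate protonation anti to C20; C13=C14 geometry from the (E)-enol triflate with retention.

Key step: step 3

Remark on the chemistry: 3 is carried on as a mixture of epimers at the methylated carbon, because this centre is planarised again in step 2. The (E)-selectivity of step 10 under non-chelating conditions is an assumption; 17 is taken to be separable from any (Z)-isomer. tert-Butyl 4-chloro-3-oxobutanoate is taken as commercially available.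

**Route**

Step 1
Reactants: 1 (S)-(+)-carvone
Product: 3 (5S,6R)-2,6-dimethyl-5-(prop-1-en-2-yl)cyclohex-2-en-1-one (trans-6-methylcarvone; the minor epimer is carried along), via carvone lithium enolate 2 (not isolated)
Conditions: LiN(iPr)2 (1.1 equiv), THF, −78 °C; then MeI, −78 to 0 °C
Reagents that add atoms: iodomethane, CI
Why: Kinetic alpha'-deprotonation of the cross-conjugated enone and SN2 methylation (enolate alkylation) introduce C20; the methyl should enter mainly anti to the isopropenyl group, but this centre is planarised again in step 2, so its configuration does not matter.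

Step 2
Reactants: 3 trans-6-methylcarvone
Product: 5 (5R,6R)-2,6-dimethyl-5-(prop-1-en-2-yl)-6-(prop-2-en-1-yl)cyclohex-2-en-1-one, via lithium enolate 4 (not isolated)
Conditions: LiN(iPr)2 (1.2 equiv), THF, −78 to 0 °C; DMPU, allyl bromide, −78 °C to rt
Reagents that add atoms: allyl bromide, C=CCBr
Why: A second enolate alkylation creates the quaternary C10; allyl bromide should approach the tetrasubstituted enolate on the face anti to the neighbouring isopropenyl group, which places the allyl arm trans to isopropenyl and the methyl cis, the arrangement that leads to a trans ring fusion.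

Step 3
Reactants: 5 (5R,6R)-6-allyl-6-methylcarvone
Product: 6 (4aR,7R,8aR)-7-methoxy-2,5,5,8a-tetramethyl-4a,5,6,7,8,8a-hexahydronaphthalen-1(4H)-one (trans-fused; OMe equatorial, anti to the angular methyl)
Conditions: CF3SO3H (0.1 equiv), (CF3)2CHOH–MeOH 9:1, 0.02 M, 0 °C to rt
Reagents that add atoms: methanol, CO
Why: Proposed new method: Markovnikov protonation of the isopropenyl group (the most basic alkene; the allyl group and the enone are far less nucleophilic) gives the tertiary C4 cation, the terminal allyl carbon C3 attacks it, and methanol captures the developing secondary C2 cation, so that the C3–C4 bond, the quaternary C4 and the C2–OMe bond arise in one operation; the closest known reaction type is the Brønsted acid-initiated cation–olefin cyclisation of 1,5- and 1,6-dienes with solvolytic termination (formolysis of 5-hexenyl systems, polyene cyclisations in fluorinated alcohols), the untested part being interception of the cyclohexyl cation by an alcohol in a substrate that carries a conjugated ketone. Ring A closes in the 6-endo-trig mode with respect to the C2=C3 bond, the 5-exo alternative being excluded because it would put the charge on a primary carbon. The trans ring fusion follows from the trans arrangement of the allyl and isopropenyl arms on C10 and C5 set in step 2, since these arms can only meet from a diequatorial chair-like array. C2 is controlled by anti addition across C2=C3 in that chair transition state, which makes the new C–O bond equatorial, and by the two syn-axial methyl groups on C4 and C10, which block the axial face, so that OMe should end up trans to the angular methyl. The step needs chemoselective initiation, ring closure faster than reversible methanol addition at C4 or proton loss towards the isopropylidene isomer (which would endanger C5), and capture at C2 faster than elimination or hydride shift; dilution, low temperature, the weakly nucleophilic ionising solvent and an excess of methanol serve this purpose.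

Step 4
Reactants: 6 methoxy enone
Product: 8 (4aR,7R,8aR)-7-methoxy-2,5,5,8a-tetramethyl-3,4,4a,5,6,7,8,8a-octahydronaphthalen-1-yl trifluoromethanesulfonate, via lithium enolate 7 (not isolated)
Conditions: LiBH(sec-Bu)3 (1.05 equiv), THF, −78 °C; then PhN(SO2CF3)2, −78 to 0 °C
Reagents that add atoms: N-phenylbis(trifluoromethanesulfonimide), O=S(=O)(N(c1ccccc1)S(=O)(=O)C(F)(F)F)C(F)(F)F
Why: Conjugate hydride addition to the hindered enone generates the C9 enolate regiospecifically and O-sulfonylation traps it (reductive enol triflation); no stereocentre is created because C8 is sp2 in the product.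

Step 5
Reactants: 8 enol triflate
Product: 9 methyl (4aR,7R,8aR)-7-methoxy-2,5,5,8a-tetramethyl-3,4,4a,5,6,7,8,8a-octahydronaphthalene-1-carboxylate
Conditions: Pd(OAc)2 (5 mol%), 1,3-bis(diphenylphosphino)propane, CO (1 atm), MeOH, Et3N, DMF, 70 °C
Reagents that add atoms: carbon monoxide, [C-]#[O+]; methanol, CO
Why: Pd-catalysed alkoxycarbonylation of an alkenyl triflate (oxidative addition to zerovalent palladium, CO insertion, methanolysis of the acyl complex) attaches C11 to C9, as is usual for hindered 2,6,6-trisubstituted cyclohexenyl triflates.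

Step 6
Reactants: 9 conjugated ester
Product: 11 methyl (1R,4aR,7R,8aR)-7-methoxy-5,5,8a-trimethyl-2-methylidenedecahydronaphthalene-1-carboxylate, via lithium dienolate 10 (not isolated)
Conditions: LiN(iPr)2 (1.3 equiv), THF–DMPU, −78 to −40 °C; then AcOH in THF, −78 °C
Reagents that add atoms: none
Why: Deconjugative protonation of an enoate: the lithium amide bound to the ester carbonyl should remove a proton from the gamma-methyl group syn to the ester (C17; the ring methylene C7 is anti and out of reach), and kinetic alpha-protonation of the dienolate at C9 on the face anti to the angular methyl should set C9 (H axial, ester equatorial) and leave the C8=C17 exocyclic alkene.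

Step 7
Reactants: 11 deconjugated ester
Product: 13 (1R,4aR,7R,8aR)-7-methoxy-5,5,8a-trimethyl-2-methylidenedecahydronaphthalene-1-carbaldehyde, via aluminium hemiacetal 12 (not isolated)
Conditions: (iBu)2AlH (1.1 equiv), CH2Cl2, −78 °C; MeOH, then aqueous potassium sodium tartrate
Reagents that add atoms: none
Why: Partial reduction of an ester to the aldehyde: the hindered ester should stop at the tetrahedral aluminium hemiacetal at −78 °C, and the cold, near-neutral work-up is meant to avoid epimerisation at C9 or migration of the alkene into conjugation.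

Step 8
Reactants: 13 aldehyde
Product: 14 (1R,4aR,7R,8aR)-1-ethenyl-7-methoxy-5,5,8a-trimethyl-2-methylidenedecahydronaphthalene
Conditions: Ph3PCH3Br, KOtBu, THF, 0 °C; then 13, −78 to 0 °C
Reagents that add atoms: methyltriphenylphosphonium bromide, C[P+](c1ccccc1)(c1ccccc1)c1ccccc1.[Br-]
Why: Wittig methylenation with the non-stabilised ylide; addition to the aldehyde at low temperature should be faster than enolisation of the allylic alpha-stereocentre, so C9 is kept.

Step 9
Reactants: 15 tert-butyl 4-chloro-3-oxobutanoate
Product: 16 tert-butyl 4-(acetyloxy)-3-oxobutanoate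
Conditions: KOAc (1.5 equiv), AcOH (1 equiv), DMF, rt
Reagents that add atoms: potassium acetate, CC(=O)[O-].[K+]
Why: SN2 displacement of the activated alpha-chloro ketone chloride by acetate, buffered by acetic acid against enolate side reactions, installs the C16 acetate at the outset.

Step 10
Reactants: 16 tert-butyl 4-(acetyloxy)-3-oxobutanoate
Product: 17 tert-butyl (2E)-4-(acetyloxy)-3-{[(trifluoromethyl)sulfonyl]oxy}but-2-enoate (triflate trans to the ester, acetoxymethyl cis to it)
Conditions: (CF3SO2)2O, DBU, CH2Cl2, −78 to 0 °C
Reagents that add atoms: trifluoromethanesulfonic anhydride, O=S(=O)(OS(=O)(=O)C(F)(F)F)C(F)(F)F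
Why: O-Sulfonylation of the beta-keto ester enolate (enol triflate formation); with the non-chelating amidinium counter-ion the enolate should react from its extended form and give the (E)-enol triflate, so that the acetoxymethyl group lies cis to the future carboxyl group.

Step 11
Reactants: 14 vinyl decalin; 17 (E)-enol triflate
Product: 20 tert-butyl (2Z)-4-(acetyloxy)-3-{2-[(1R,4aR,7R,8aR)-7-methoxy-5,5,8a-trimethyl-2-methylidenedecahydronaphthalen-1-yl]ethyl}but-2-enoate, via alkylzirconocene chloride 18 (not isolated), via alkylzinc chloride 19 (not isolated)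
Conditions: Cp2Zr(H)Cl (1.1 equiv; Cp = cyclopentadienyl), THF, rt; ZnCl2 (1.2 equiv), 0 °C; then 17, PdCl2(dppf) (5 mol%; dppf = 1,1'-bis(diphenylphosphino)ferrocene), rt to 40 °C
Reagents that add atoms: none
Why: Hydrozirconation should occur at the monosubstituted vinyl group (much faster than at the hindered 1,1-disubstituted C8=C17 alkene) and place zirconium on the terminal carbon C12; transmetalation to zinc and Negishi sp3–sp2 coupling with the enol triflate then form C12–C13 with retention of alkene geometry, so the (Z)-configured C13=C14 bond follows from the (E)-triflate, and the acetate and tert-butyl ester tolerate the neutral organozinc.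

Step 12
Reactants: 20 tert-butyl ester
Product: 22 (2Z)-4-(acetyloxy)-3-{2-[(1R,4aR,7R,8aR)-7-methoxy-5,5,8a-trimethyl-2-methylidenedecahydronaphthalen-1-yl]ethyl}but-2-enoic acid (CNP0155807.1), via trimethylsilyl ester 21 (not isolated)
Conditions: Me3SiOSO2CF3 (3 equiv), 2,6-lutidine (4 equiv), CH2Cl2, 0 °C; then aqueous NaH2PO4
Reagents that add atoms: none
Why: Silyl triflate-mediated cleavage of the tert-butyl ester (O-silylation, loss of isobutene) under buffered non-protic conditions should spare the exocyclic alkene, the allylic acetate and the methyl ether; hydrolysis of the silyl ester on work-up releases the acid, which cannot lactonise because C16–O stays acetylated throughout.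

**Compound list**

1 | (S)-(+)-carvone, (5S)-2-methyl-5-(prop-1-en-2-yl)cyclohex-2-en-1-one | CC1=CC[C@H](C(C)=C)CC1=O | starting material
2 | lithium enolate of 1 (cross-conjugated dienolate) | CC1=CC[C@H](C(C)=C)C=C1[O-].[Li+] | intermediate
3 | (5S,6R)-2,6-dimethyl-5-(prop-1-en-2-yl)cyclohex-2-en-1-one (trans-6-methylcarvone) | CC1=CC[C@H](C(C)=C)[C@@H](C)C1=O | intermediate
4 | lithium enolate of 3 | CC1=CC[C@H](C(C)=C)C(C)=C1[O-].[Li+] | intermediate
5 | (5R,6R)-2,6-dimethyl-5-(prop-1-en-2-yl)-6-(prop-2-en-1-yl)cyclohex-2-en-1-one | CC1=CC[C@H](C(C)=C)[C@@](C)(CC=C)C1=O | intermediate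
6 | (4aR,7R,8aR)-7-methoxy-2,5,5,8a-tetramethyl-4a,5,6,7,8,8a-hexahydronaphthalen-1(4H)-one | CC1=CC[C@@H]2C(C)(C)C[C@@H](OC)C[C@@]2(C)C1=O | intermediate
7 | lithium (4aR,7R,8aR)-7-methoxy-2,5,5,8a-tetramethyl-3,4,4a,5,6,7,8,8a-octahydronaphthalen-1-olate | CC=1CC[C@@H]2C(C)(C)C[C@@H](OC)C[C@@]2(C)C=1[O-].[Li+] | intermediate
8 | (4aR,7R,8aR)-7-methoxy-2,5,5,8a-tetramethyl-3,4,4a,5,6,7,8,8a-octahydronaphthalen-1-yl trifluoromethanesulfonate | CC=1CC[C@@H]2C(C)(C)C[C@@H](OC)C[C@@]2(C)C=1OS(=O)(=O)C(F)(F)F | intermediate
9 | methyl (4aR,7R,8aR)-7-methoxy-2,5,5,8a-tetramethyl-3,4,4a,5,6,7,8,8a-octahydronaphthalene-1-carboxylate | CC=1CC[C@@H]2C(C)(C)C[C@@H](OC)C[C@@]2(C)C=1C(=O)OC | intermediate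
10 | lithium dienolate of 9 (ketene acetal with exocyclic C8=C17) | C=C1CC[C@@H]2C(C)(C)C[C@@H](OC)C[C@@]2(C)C1=C(OC)[O-].[Li+] | intermediate
11 | methyl (1R,4aR,7R,8aR)-7-methoxy-5,5,8a-trimethyl-2-methylidenedecahydronaphthalene-1-carboxylate | C=C1CC[C@@H]2C(C)(C)C[C@@H](OC)C[C@@]2(C)[C@@H]1C(=O)OC | intermediate
12 | diisobutylaluminium hemiacetal of 11 | C=C1CC[C@@H]2C(C)(C)C[C@@H](OC)C[C@@]2(C)[C@@H]1C(OC)O[Al](CC(C)C)CC(C)C | intermediate
13 | (1R,4aR,7R,8aR)-7-methoxy-5,5,8a-trimethyl-2-methylidenedecahydronaphthalene-1-carbaldehyde | C=C1CC[C@@H]2C(C)(C)C[C@@H](OC)C[C@@]2(C)[C@@H]1C=O | intermediate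
14 | (1R,4aR,7R,8aR)-1-ethenyl-7-methoxy-5,5,8a-trimethyl-2-methylidenedecahydronaphthalene | C=C1CC[C@@H]2C(C)(C)C[C@@H](OC)C[C@@]2(C)[C@@H]1C=C | intermediate
15 | tert-butyl 4-chloro-3-oxobutanoate | O=C(CCl)CC(=O)OC(C)(C)C | starting material
16 | tert-butyl 4-(acetyloxy)-3-oxobutanoate | CC(=O)OCC(=O)CC(=O)OC(C)(C)C | intermediate
17 | tert-butyl (2E)-4-(acetyloxy)-3-{[(trifluoromethyl)sulfonyl]oxy}but-2-enoate | FC(F)(F)S(=O)(=O)O/C(=C/C(=O)OC(C)(C)C)COC(C)=O | intermediate
18 | chlorobis(cyclopentadienyl){2-[(1R,4aR,7R,8aR)-7-methoxy-5,5,8a-trimethyl-2-methylidenedecahydronaphthalen-1-yl]ethyl}zirconium | C=C1CC[C@@H]2C(C)(C)C[C@@H](OC)C[C@@]2(C)[C@@H]1CC[Zr](Cl)(C1C=CC=C1)C1C=CC=C1 | intermediate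
19 | chloro{2-[(1R,4aR,7R,8aR)-7-methoxy-5,5,8a-trimethyl-2-methylidenedecahydronaphthalen-1-yl]ethyl}zinc | C=C1CC[C@@H]2C(C)(C)C[C@@H](OC)C[C@@]2(C)[C@@H]1CC[Zn]Cl | intermediate
20 | tert-butyl (2Z)-4-(acetyloxy)-3-{2-[(1R,4aR,7R,8aR)-7-methoxy-5,5,8a-trimethyl-2-methylidenedecahydronaphthalen-1-yl]ethyl}but-2-enoate | C=C1CC[C@@H]2C(C)(C)C[C@@H](OC)C[C@@]2(C)[C@@H]1CC/C(=C/C(=O)OC(C)(C)C)COC(C)=O | intermediate
21 | trimethylsilyl ester of 22 | C=C1CC[C@@H]2C(C)(C)C[C@@H](OC)C[C@@]2(C)[C@@H]1CC/C(=C/C(=O)O[Si](C)(C)C)COC(C)=O | intermediate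
22 | (2Z)-4-(acetyloxy)-3-{2-[(1R,4aR,7R,8aR)-7-methoxy-5,5,8a-trimethyl-2-methylidenedecahydronaphthalen-1-yl]ethyl}but-2-enoic acid | C=C1CC[C@@H]2C(C)(C)C[C@@H](OC)C[C@@]2(C)[C@@H]1CC/C(=C/C(=O)O)COC(C)=O | target

**Count**

Total steps: 12 (steps 1–8 and 11–12 on the main line, steps 9–10 for the side-chain fragment).
Longest linear sequence: 10 steps from (S)-carvone (steps 1–8, 11, 12).

**Steps most likely to fail, with fallbacks**

Step 3 (the proposed new method). Methanol may add to the C4 cation faster than the ring closes, with a tertiary ether that does not re-ionise. The C2 cation may also lose a proton or suffer a hydride shift before methanol arrives. Reversible proton loss towards the isopropylidene isomer would scramble C5. The fallback uses known chemistry: formolytic cation–olefin cyclisation with carboxylate termination, then ester cleavage and O-methylation, so that ring closure no longer depends on an alcohol being present in the ionising medium and the ether bond is made separately. It sets out from 5: anhydrous formic acid at room temperature should give the equatorial formate (4aR,7R,8aR)-7-(formyloxy)-2,5,5,8a-tetramethyl-4a,5,6,7,8,8a-hexahydronaphthalen-1(4H)-one F1. Methanolysis (K2CO3, MeOH) should give the alcohol (4aR,7R,8aR)-7-hydroxy-2,5,5,8a-tetramethyl-4a,5,6,7,8,8a-hexahydronaphthalen-1(4H)-one F2. Methylation with MeOSO2CF3 and 2,6-di-tert-butyl-4-methylpyridine in CH2Cl2 comes back to the route at 6.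

Step 11. Hydrozirconation may not discriminate well enough between the vinyl group and the exocyclic methylene, the transfer from zirconium to zinc may be slow, and beta-hydride elimination, ionisation of the allylic acetate by zerovalent palladium or loss of alkene geometry may erode the coupling. The fallback builds the chain stepwise from the aldehyde without any hydrometalation and takes the alkene geometry from a chelation-controlled enol triflate. It sets out from 13: Horner–Wadsworth–Emmons olefination with the dianion of tert-butyl 4-(diethoxyphosphoryl)-3-oxobutanoate (NaH, then n-BuLi, THF) should give tert-butyl (4E)-5-[(1R,4aR,7R,8aR)-7-methoxy-5,5,8a-trimethyl-2-methylidenedecahydronaphthalen-1-yl]-3-oxopent-4-enoate F3. Conjugate reduction with [(Ph3P)CuH]6 should give the saturated beta-keto ester tert-butyl 5-[(1R,4aR,7R,8aR)-7-methoxy-5,5,8a-trimethyl-2-methylidenedecahydronaphthalen-1-yl]-3-oxopentanoate F4. Triflation under chelating conditions ((CF3SO2)2O, Et3N, LiOSO2CF3, CH2Cl2) should give tert-butyl (2Z)-5-[(1R,4aR,7R,8aR)-7-methoxy-5,5,8a-trimethyl-2-methylidenedecahydronaphthalen-1-yl]-3-{[(trifluoromethyl)sulfonyl]oxy}pent-2-enoate F5. Negishi coupling of F5 with AcOCH2ZnBr (from bromomethyl acetate and zinc) and PdCl2(dppf) puts the acetoxymethyl group cis to the ester and comes back to the route at 20.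

Step 6. The base may remove a proton from the ring methylene C7 instead of the C17 methyl group, which would lead to the endocyclic isomer, or the dienolate may be protonated at the gamma carbon and return 9. The fallback is the photochemical deconjugation of alpha,beta-unsaturated esters, where a light-induced 1,5-hydrogen shift can only take a hydrogen from the gamma-carbon syn to the carbonyl group. It sets out from 9: irradiation at 254 nm in hexane with a catalytic amount of 1,2-dimethylimidazole should give the photodienol methyl ketene hemiacetal F6, whose base-catalysed ketonisation at C9 from the face anti to the angular methyl comes back to the route at 11.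

**Further compounds**

F1 | step 3 | (4aR,7R,8aR)-7-(formyloxy)-2,5,5,8a-tetramethyl-4a,5,6,7,8,8a-hexahydronaphthalen-1(4H)-one | CC1=CC[C@@H]2C(C)(C)C[C@@H](OC=O)C[C@@]2(C)C1=O
F2 | step 3 | (4aR,7R,8aR)-7-hydroxy-2,5,5,8a-tetramethyl-4a,5,6,7,8,8a-hexahydronaphthalen-1(4H)-one | CC1=CC[C@@H]2C(C)(C)C[C@@H](O)C[C@@]2(C)C1=O
F3 | step 11 | tert-butyl (4E)-5-[(1R,4aR,7R,8aR)-7-methoxy-5,5,8a-trimethyl-2-methylidenedecahydronaphthalen-1-yl]-3-oxopent-4-enoate | C=C1CC[C@@H]2C(C)(C)C[C@@H](OC)C[C@@]2(C)[C@@H]1/C=C/C(=O)CC(=O)OC(C)(C)C
F4 | step 11 | tert-butyl 5-[(1R,4aR,7R,8aR)-7-methoxy-5,5,8a-trimethyl-2-methylidenedecahydronaphthalen-1-yl]-3-oxopentanoate | C=C1CC[C@@H]2C(C)(C)C[C@@H](OC)C[C@@]2(C)[C@@H]1CCC(=O)CC(=O)OC(C)(C)C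
F5 | step 11 | tert-butyl (2Z)-5-[(1R,4aR,7R,8aR)-7-methoxy-5,5,8a-trimethyl-2-methylidenedecahydronaphthalen-1-yl]-3-{[(trifluoromethyl)sulfonyl]oxy}pent-2-enoate | C=C1CC[C@@H]2C(C)(C)C[C@@H](OC)C[C@@]2(C)[C@@H]1CC/C(OS(=O)(=O)C(F)(F)F)=C/C(=O)OC(C)(C)C
F6 | step 6 | photodienol of 9 (methyl ketene hemiacetal with exocyclic C8=C17) | C=C1CC[C@@H]2C(C)(C)C[C@@H](OC)C[C@@]2(C)C1=C(O)OC
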